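## Analysis of the target

The target is a 2,3-dihydro-1,4-benzodioxine. Benzene ring A is fused to dioxane ring B. C2 (Cα) carries ring C, a 3,4-dihydroxy-5-methoxyphenyl group; C3 (Cβ) carries a hydroxymethyl group (Cγ); C5 carries OMe and C7 an (E)-3-hydroxyprop-1-enyl chain. C2 and C3 are the only stereocentres. They are adjacent, (2S,3R), with aryl and hydroxymethyl cis, which is the less stable arrangement on this ring. The two ring A oxygens are not equivalent: O4 sits on C4a between C5–OMe and C8a and is para to the C7 chain, whereas O1 sits on C8a, meta to the chain. Any construction from a free ring A catechol therefore has a regiochemical problem on top of the stereochemical one. The sensitive groups are the ring C catechol (easily oxidised), the coniferyl-type allylic alcohol (ionises in acid) and the benzylic C2–O1 aryl ether, which can open to a quinone methide in base or a benzylic cation in acid and re-close as the trans isomer. The difficulty is to set the cis relationship with absolute control, keep it through deprotection, and unveil the oxygen functions in an order the allylic alcohol tolerates. The plan rests on one correspondence: C8a is the brominated carbon of 5-bromovanillin (1), the phenol oxygen of 1 (flanked by OMe) is O4, and its formyl carbon is the first carbon of the C7 chain.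

## Retrosynthetic reasoning

**Side chain.** The allylic alcohol of 19 is made last. The C7 chain is cut at the C=C bond, leading through enoate 18 back to aldehyde 17. Forward, a stabilised phosphorus ylide has to give the E alkene and an aluminium hydride has to reduce the ester in the 1,2-sense. Both are run on the unprotected compound, so no protecting group has to be removed once the allylic alcohol exists.

**Protecting groups.** 17 is traced to 16, in which the aldehyde is a dimethyl acetal, the Cγ hydroxyl a silyl ether and the two phenols MOM ethers. All four withstand base, organomagnesium reagents and hydride, and all four leave in a single acid treatment.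

**Ring B (key disconnection).** Ring B of 16 is opened at the aryl–oxygen bond O1–C8a, giving bromo alcohol 15. This bond is preferred to either C–O bond at a stereocentre because forming it touches neither C2 nor C3, so the anti arrangement of 15 becomes the cis arrangement of 16 without any substitution at carbon. It is preferred to O4–C4a because 15 then derives from 1, which has bromine on exactly the carbon that must become C8a. The forward reaction is a copper-catalysed intramolecular O-arylation of a secondary benzylic alcohol.

**Carbinol centre.** 15 is cut at the C1–H bond to ketone 14, so that the resident C2 centre directs the hydride. A non-chelated, Felkin–Anh-type delivery to such an α-aryloxy ketone leads to the syn alcohol and hence to the trans-dioxane. The anti alcohol needs a hydride bound to a metal that bridges the carbonyl and aryloxy oxygens. The relative configuration of the target is decided here, and the diastereomers can be separated before the ring is closed.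

**Ring C–C1 bond.** 14 is cut between the carbonyl carbon and ring C, giving N-methoxy-N-methylamide 7 and arylmagnesium reagent 12, made from bromide 11. The acyl substitution stops at the ketone because adduct 13 survives until work-up. Magnesium is chosen because it does not exchange with the ring A bromide.

**O4–C3 bond.** 7 comes from ester 6, which is cut at the ether bond into phenol 2 and hydroxy ester 5. The forward reaction is a redox condensation with inversion at a carbon next to an ester, so (S)-5 gives (R)-6. 5 is the primary silyl ether of diol 4, obtained from chiral-pool acetonide 3; 2 is the acetal of 1.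

**Ring C.** 11 is the bis-MOM ether of catechol 10. 10 comes from aldehyde 8 by oxidative replacement of the formyl group by hydroxyl via formate 9, which puts bromine meta to OMe and para to the central oxygen.

## Alternatives that were turned down

**Alternative 1:** The C2–C3 bond and the Cγ–O bond are both cut. A triplet-state [2+2] photocycloaddition (Paternò–Büchi) of ring C aldehyde A2 with ring A aryl vinyl ether A3 would give cis-oxetane A1. After the ring A phenol is unmasked, its phenoxide would open the oxetane at the benzylic carbon with inversion, forming O1–C2 and releasing the Cγ hydroxyl.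
- *For:* it is by far the shortest plan, the only one that makes a C–C bond and both stereocentres in one step, and the oxetane oxygen becomes the Cγ hydroxyl with no redox change. On step economy it is stronger than the chosen route.
- *Against:* oxygenated benzaldehydes have low-lying π,π* triplets and add poorly to alkenes (the pivalates in A2 only mitigate this), and an aryl vinyl ether is a weak partner. Closure of the 1,4-biradical gives no dependable cis preference. Nothing controls absolute configuration, so A1 would be racemic and need resolution. The ring expansion needs a clean SN2 at an electron-rich benzylic oxetane carbon, where the Lewis acid activation an oxetane requires invites ionisation.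
- *Comparison:* the chosen route is longer, but C3 comes from the chiral pool, C2 from a substrate-directed reduction, and the ring closure cannot change either.

**Alternative 2:** The O4–C3 bond is cut. In epoxy phenol A5 the ring A phenoxide would attack the internal epoxide carbon in a 6-exo-tet opening with inversion, closing ring B and freeing the Cγ hydroxyl to give enoate A4.
- *For:* the closure is stereospecific, metal-free, favoured over the 7-endo mode, and the enoate is already in place. As a single reaction it is probably more certain than a copper-catalysed arylation; that point goes to this alternative.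
- *Against:* A5 already contains the O1–C2 benzylic aryl ether with defined configuration, next to an epoxide of defined configuration and a free phenol on the adjacent ring A carbon. Making it needs a ring A catechol differentiated so that the oxygen meta to the chain is etherified. It also needs an etherification at an electron-rich secondary benzylic carbon that must not ionise, and control of an epoxide centre with no directing hydroxyl.
- *Comparison:* the difficulty is moved upstream rather than removed. In the chosen route the regiochemistry is bought with 1 and both stereocentres come from reactions at carbons that are not benzylic-cation prone (an α-ester carbon) or not substituted at all.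

**Alternative 3:** The C2–O1 bond and the aryl–O4 bond are both cut. The phenoxide of bromophenol A7 would open trans-epoxide A8 at the benzylic carbon with inversion, and the liberated C3 alkoxide would be arylated at the neighbouring C–Br carbon under copper catalysis, giving aldehyde A6 in one flask.
- *For:* it is convergent, both stereocentres would come from one catalytic asymmetric epoxidation, and it needs roughly half the steps. On step economy and on catalytic rather than substrate control it is stronger.
- *Against:* A7 has bromine between the two oxygens and is not a stock compound in the way 1 is. A hindered ortho-bromophenoxide has to open A8 intermolecularly at elevated temperature. The tri-oxygenated aryl group makes the benzylic carbon borderline SN1, so inversion is not assured and attack at the other epoxide carbon competes. Any erosion appears as the trans isomer or a regioisomer that the arylation carries forward, and a free aldehyde is exposed to hot base.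
- *Comparison:* the chosen route uses the same kind of ring-closing arylation but applies it to a purified, diastereomerically defined precursor (15), and never performs a substitution at the benzylic carbon.

Key step: step 10

Remark on the chemistry: all dioxane names use one fixed numbering, O1–C2(aryl)–C3(CH2O)–O4–C4a–C5(OMe)–C6–C7(chain)–C8–C8a, even where a nomenclature rule would renumber. In the open-chain compounds C1, C2, C3 of the propane are Cα, Cβ, Cγ.

## Route

Step 1
Reactants: 1 3-bromo-4-hydroxy-5-methoxybenzaldehyde (5-bromovanillin)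
Product: 2 2-bromo-4-(dimethoxymethyl)-6-methoxyphenol
Conditions: HC(OMe)3, MeOH, p-TsOH·H2O (cat.), rt; Et3N quench; used crude
Reagents that add atoms: trimethyl orthoformate COC(OC)OC; methanol CO
Why: Acid-catalysed acetalisation with the orthoformate as water scavenger; the aldehyde must be masked against the organomagnesium and hydride steps. The phenolic acetal hydrolyses easily, so it is quenched with base and not passed through acidic silica.

Step 2
Reactants: 3 methyl (S)-2,2-dimethyl-1,3-dioxolane-4-carboxylate
Product: 4 methyl (S)-2,3-dihydroxypropanoate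
Conditions: p-TsOH·H2O (cat.), MeOH, rt
Reagents that add atoms: none
Why: Acid-catalysed transacetalisation to methanol frees the diol; no bond to the stereocentre is broken and the methyl ester is unchanged in methanol.

Step 3
Reactants: 4 methyl (S)-2,3-dihydroxypropanoate
Product: 5 methyl (S)-3-[(tert-butyldimethylsilyl)oxy]-2-hydroxypropanoate
Conditions: TBSCl (1.05 equiv), imidazole, CH2Cl2, 0 °C
Reagents that add atoms: tert-butyldimethylsilyl chloride CC(C)(C)[Si](C)(C)Cl
Why: Selective silylation of the primary hydroxyl; the secondary hydroxyl next to the ester is more hindered and less nucleophilic.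

Step 4
Reactants: 2 2-bromo-4-(dimethoxymethyl)-6-methoxyphenol; 5 methyl (S)-3-[(tert-butyldimethylsilyl)oxy]-2-hydroxypropanoate
Product: 6 methyl (R)-2-[2-bromo-4-(dimethoxymethyl)-6-methoxyphenoxy]-3-[(tert-butyldimethylsilyl)oxy]propanoate
Conditions: PPh3, DIAD, THF, 0 °C → rt
Reagents that add atoms: none
Why: Mitsunobu reaction; the acidic, bromine-flanked phenol displaces the activated secondary hydroxyl in an SN2 step that the adjacent ester accelerates, so C2 is inverted from S to R and the future O4–C3 bond is made with the required configuration. Acetal, silyl ether and aryl bromide are inert under these near-neutral conditions.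

Step 5
Reactants: 6 methyl (R)-2-[2-bromo-4-(dimethoxymethyl)-6-methoxyphenoxy]-3-[(tert-butyldimethylsilyl)oxy]propanoate
Product: 7 (R)-2-[2-bromo-4-(dimethoxymethyl)-6-methoxyphenoxy]-3-[(tert-butyldimethylsilyl)oxy]-N-methoxy-N-methylpropanamide
Conditions: MeNH(OMe)·HCl, i-PrMgCl, THF, −20 °C
Reagents that add atoms: N,O-dimethylhydroxylamine hydrochloride CNOC.Cl
Why: Weinreb amide formation by aminolysis of the ester with the magnesium amide generated in the flask; at −20 °C this weakly basic amide should not deprotonate the α-aryloxy centre, and bromine–magnesium exchange on the electron-rich ring is too slow to compete.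

Step 6
Reactants: 8 5-bromo-2-hydroxy-3-methoxybenzaldehyde
Product: 10 5-bromo-3-methoxybenzene-1,2-diol, via aryl formate 9 (not isolated)
Conditions: H2O2 (30 % aq.), NaOH (aq.), THF, 0 °C → rt, N2; then dilute HCl to pH 3
Reagents that add atoms: hydrogen peroxide OO
Why: Dakin oxidation; hydroperoxide adds to the aldehyde, the electron-rich aryl group migrates to oxygen and formate 9 is saponified in the flask, so the formyl-bearing carbon becomes the second catechol carbon of ring C.

Step 7
Reactants: 10 5-bromo-3-methoxybenzene-1,2-diol
Product: 11 5-bromo-1-methoxy-2,3-bis(methoxymethoxy)benzene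
Conditions: MOMCl, i-Pr2NEt, CH2Cl2, 0 °C → rt
Reagents that add atoms: chloromethyl methyl ether COCCl
Why: Double O-alkylation of the catechol (MOM protection); MOM ethers withstand magnesium, hydride and hot carbonate and leave in the same acid step as the acetal and silyl ether.

Step 8
Reactants: 11 5-bromo-1-methoxy-2,3-bis(methoxymethoxy)benzene; 7 (R)-2-[2-bromo-4-(dimethoxymethyl)-6-methoxyphenoxy]-3-[(tert-butyldimethylsilyl)oxy]-N-methoxy-N-methylpropanamide
Product: 14 (R)-2-[2-bromo-4-(dimethoxymethyl)-6-methoxyphenoxy]-3-[(tert-butyldimethylsilyl)oxy]-1-[3-methoxy-4,5-bis(methoxymethoxy)phenyl]propan-1-one, via arylmagnesium bromide 12 (not isolated), via tetrahedral magnesium adduct 13 (not isolated)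
Conditions: 11, Mg, I2 (cat.), THF, 50 °C; transfer off excess Mg; then 7, THF, −20 → 0 °C; cold aq. NH4Cl
Reagents that add atoms: none
Why: Weinreb ketone synthesis; the Grignard reagent 12 adds once to the amide, and the chelated adduct 13 does not collapse before work-up, so no tertiary alcohol forms. A magnesium reagent is used because it does not undergo halogen–metal exchange with the ring A bromide, and the cold buffered quench protects the now more acidic α-centre.

Step 9
Reactants: 14 (R)-2-[2-bromo-4-(dimethoxymethyl)-6-methoxyphenoxy]-3-[(tert-butyldimethylsilyl)oxy]-1-[3-methoxy-4,5-bis(methoxymethoxy)phenyl]propan-1-one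
Product: 15 (1S,2R)-2-[2-bromo-4-(dimethoxymethyl)-6-methoxyphenoxy]-3-[(tert-butyldimethylsilyl)oxy]-1-[3-methoxy-4,5-bis(methoxymethoxy)phenyl]propan-1-ol (anti, erythro)
Conditions: Zn(BH4)2 (from ZnCl2 and NaBH4), Et2O, −30 → 0 °C; then H2O
Reagents that add atoms: none
Why: Chelation-controlled (Cram-chelate) hydride reduction; zinc bridges the carbonyl oxygen and the aryloxy oxygen on C2, and hydride attacks the face on the side of the C2 hydrogen rather than the CH2OTBS group, which should give the 1S,2R anti alcohol. A bulky non-chelating hydride would follow the Felkin–Anh polar model to the syn isomer and hence to the trans-dioxane, so chelation is essential; the diastereomers are separable here.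

Step 10
Reactants: 15 (1S,2R)-2-[2-bromo-4-(dimethoxymethyl)-6-methoxyphenoxy]-3-[(tert-butyldimethylsilyl)oxy]-1-[3-methoxy-4,5-bis(methoxymethoxy)phenyl]propan-1-ol
Product: 16 (2S,3R)-3-{[(tert-butyldimethylsilyl)oxy]methyl}-7-(dimethoxymethyl)-5-methoxy-2-[3-methoxy-4,5-bis(methoxymethoxy)phenyl]-2,3-dihydro-1,4-benzodioxine (cis)
Conditions: CuI (10 mol %), 3,4,7,8-tetramethyl-1,10-phenanthroline (20 mol %), Cs2CO3 (2 equiv), toluene (0.05 M), 110 °C, Ar
Reagents that add atoms: none
Why: Intramolecular Ullmann-type etherification, the copper-catalysed O-arylation of an aliphatic alcohol by an ortho-bromoaryl ether that is an established route to 2,3-dihydro-1,4-benzodioxines (the palladium-catalysed version with bulky phosphines is its closest relative). Cs2CO3 deprotonates the benzylic hydroxyl reversibly, the alkoxide binds phenanthroline-ligated monovalent copper, the copper alkoxide adds oxidatively to the C–Br bond five atoms away to give a trivalent copper aryl alkoxide, and C–O reductive elimination releases 16 and CuBr. Ring B is closed as a six-membered ring by bonding O1 to C8a, a 6-exo closure at the aryl carbon in which bromide leaves from outside the new ring. No stereocentre is created and no bond to C1 or C2 of 15 is broken, so 1S,2R (anti) maps onto 2S,3R (cis). The selectivity needed is C–O coupling in preference to oxidation of the carbinol to the ketone, reductive loss of bromine and intermolecular coupling; the hydroxyl held next to the halide by the tether, exclusion of air and moderate dilution should secure it. Regiochemistry is not in question because O4 is already alkylated, and the acetal keeps ring A electron-rich, so no Smiles shift of the aryl group from O4 to the alkoxide is activated. MOM ethers, silyl ether and acetal are stable to carbonate in toluene.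

Step 11
Reactants: 16 (2S,3R)-3-{[(tert-butyldimethylsilyl)oxy]methyl}-7-(dimethoxymethyl)-5-methoxy-2-[3-methoxy-4,5-bis(methoxymethoxy)phenyl]-2,3-dihydro-1,4-benzodioxine
Product: 17 (2S,3R)-2-(3,4-dihydroxy-5-methoxyphenyl)-3-(hydroxymethyl)-5-methoxy-2,3-dihydro-1,4-benzodioxine-7-carbaldehyde
Conditions: 3 M aq. HCl, THF, 0 °C → rt, Ar
Reagents that add atoms: water O
Why: Acid hydrolysis removes the acetal (to the aldehyde), the primary silyl ether and both aryl MOM ethers in one operation, before the acid-sensitive allylic alcohol exists. The acid is kept cold and no stronger than needed, because the benzylic C2–O1 ether could ionise and re-close as the trans isomer.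

Step 12
Reactants: 17 (2S,3R)-2-(3,4-dihydroxy-5-methoxyphenyl)-3-(hydroxymethyl)-5-methoxy-2,3-dihydro-1,4-benzodioxine-7-carbaldehyde
Product: 18 methyl (E)-3-[(2S,3R)-2-(3,4-dihydroxy-5-methoxyphenyl)-3-(hydroxymethyl)-5-methoxy-2,3-dihydro-1,4-benzodioxin-7-yl]prop-2-enoate
Conditions: Ph3P=CHCO2Me (1.5 equiv), THF, rt → 40 °C, Ar
Reagents that add atoms: methyl (triphenylphosphoranylidene)acetate COC(=O)C=P(c1ccccc1)(c1ccccc1)c1ccccc1
Why: Wittig olefination with a stabilised ylide, which gives the E enoate with aromatic aldehydes; free hydroxyl groups are tolerated, and the ylide is too weakly basic to generate enough phenoxide to open ring B through a quinone methide.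

Step 13
Reactants: 18 methyl (E)-3-[(2S,3R)-2-(3,4-dihydroxy-5-methoxyphenyl)-3-(hydroxymethyl)-5-methoxy-2,3-dihydro-1,4-benzodioxin-7-yl]prop-2-enoate
Product: 19 5-[(2S,3R)-3-(hydroxymethyl)-7-[(E)-3-hydroxyprop-1-enyl]-5-methoxy-2,3-dihydro-1,4-benzodioxin-2-yl]-3-methoxybenzene-1,2-diol (target)
Conditions: i-Bu2AlH (7 equiv), THF/CH2Cl2, −78 → 0 °C; aq. potassium sodium tartrate
Reagents that add atoms: none
Why: 1,2-Reduction of the α,β-unsaturated ester with i-Bu2AlH; three equivalents are consumed by the hydroxyl groups as aluminium alkoxides, which also shield the catechol, and the excess reduces the ester to the allylic alcohol without touching the alkene. The tartrate work-up avoids acid.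

## Compound list

1 | 3-bromo-4-hydroxy-5-methoxybenzaldehyde (5-bromovanillin) | COc1cc(C=O)cc(Br)c1O | starting material
2 | 2-bromo-4-(dimethoxymethyl)-6-methoxyphenol | COc1cc(C(OC)OC)cc(Br)c1O | intermediate
3 | methyl (S)-2,2-dimethyl-1,3-dioxolane-4-carboxylate | COC(=O)[C@@H]1COC(C)(C)O1 | starting material
4 | methyl (S)-2,3-dihydroxypropanoate | COC(=O)[C@@H](O)CO | intermediate
5 | methyl (S)-3-[(tert-butyldimethylsilyl)oxy]-2-hydroxypropanoate | COC(=O)[C@@H](O)CO[Si](C)(C)C(C)(C)C | intermediate
6 | methyl (R)-2-[2-bromo-4-(dimethoxymethyl)-6-methoxyphenoxy]-3-[(tert-butyldimethylsilyl)oxy]propanoate | COC(=O)[C@H](Oc1c(Br)cc(C(OC)OC)cc1OC)CO[Si](C)(C)C(C)(C)C | intermediate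
7 | (R)-2-[2-bromo-4-(dimethoxymethyl)-6-methoxyphenoxy]-3-[(tert-butyldimethylsilyl)oxy]-N-methoxy-N-methylpropanamide | CON(C)C(=O)[C@H](Oc1c(Br)cc(C(OC)OC)cc1OC)CO[Si](C)(C)C(C)(C)C | intermediate
8 | 5-bromo-2-hydroxy-3-methoxybenzaldehyde | COc1cc(Br)cc(C=O)c1O | starting material
9 | 5-bromo-2-hydroxy-3-methoxyphenyl formate | COc1cc(Br)cc(OC=O)c1O | intermediate
10 | 5-bromo-3-methoxybenzene-1,2-diol | COc1cc(Br)cc(O)c1O | intermediate
11 | 5-bromo-1-methoxy-2,3-bis(methoxymethoxy)benzene | COc1cc(Br)cc(OCOC)c1OCOC | intermediate
12 | [3-methoxy-4,5-bis(methoxymethoxy)phenyl]magnesium bromide | COc1cc([Mg]Br)cc(OCOC)c1OCOC | intermediate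
13 | bromomagnesium alkoxide of the N-methoxy-N-methyl hemiaminal formed from 12 and 7 (C2 R; hemiaminal carbon undefined) | COc1cc(C(O[Mg]Br)(N(C)OC)[C@H](Oc2c(Br)cc(C(OC)OC)cc2OC)CO[Si](C)(C)C(C)(C)C)cc(OCOC)c1OCOC | intermediate
14 | (R)-2-[2-bromo-4-(dimethoxymethyl)-6-methoxyphenoxy]-3-[(tert-butyldimethylsilyl)oxy]-1-[3-methoxy-4,5-bis(methoxymethoxy)phenyl]propan-1-one | COc1cc(C(=O)[C@H](Oc2c(Br)cc(C(OC)OC)cc2OC)CO[Si](C)(C)C(C)(C)C)cc(OCOC)c1OCOC | intermediate
15 | (1S,2R)-2-[2-bromo-4-(dimethoxymethyl)-6-methoxyphenoxy]-3-[(tert-butyldimethylsilyl)oxy]-1-[3-methoxy-4,5-bis(methoxymethoxy)phenyl]propan-1-ol | COc1cc([C@H](O)[C@H](Oc2c(Br)cc(C(OC)OC)cc2OC)CO[Si](C)(C)C(C)(C)C)cc(OCOC)c1OCOC | intermediate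
16 | (2S,3R)-3-{[(tert-butyldimethylsilyl)oxy]methyl}-7-(dimethoxymethyl)-5-methoxy-2-[3-methoxy-4,5-bis(methoxymethoxy)phenyl]-2,3-dihydro-1,4-benzodioxine | COc1cc([C@@H]2Oc3cc(C(OC)OC)cc(OC)c3O[C@@H]2CO[Si](C)(C)C(C)(C)C)cc(OCOC)c1OCOC | intermediate
17 | (2S,3R)-2-(3,4-dihydroxy-5-methoxyphenyl)-3-(hydroxymethyl)-5-methoxy-2,3-dihydro-1,4-benzodioxine-7-carbaldehyde | COc1cc([C@@H]2Oc3cc(C=O)cc(OC)c3O[C@@H]2CO)cc(O)c1O | intermediate
18 | methyl (E)-3-[(2S,3R)-2-(3,4-dihydroxy-5-methoxyphenyl)-3-(hydroxymethyl)-5-methoxy-2,3-dihydro-1,4-benzodioxin-7-yl]prop-2-enoate | COc1cc([C@@H]2Oc3cc(/C=C/C(=O)OC)cc(OC)c3O[C@@H]2CO)cc(O)c1O | intermediate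
19 | 5-[(2S,3R)-3-(hydroxymethyl)-7-[(E)-3-hydroxyprop-1-enyl]-5-methoxy-2,3-dihydro-1,4-benzodioxin-2-yl]-3-methoxybenzene-1,2-diol | COc1cc([C@@H]2Oc3cc(/C=C/CO)cc(OC)c3O[C@@H]2CO)cc(O)c1O | target

## Step count and least certain steps

Total: 13 steps. Longest linear sequence: 10 steps (3 → 4 → 5 → 6 → 7 → 14 → 15 → 16 → 17 → 18 → 19; steps 2, 3, 4, 5, 8, 9, 10, 11, 12, 13).

**Step 10 (key step).** The most likely failure is slow oxidative addition into the electron-rich, ortho-oxygenated C–Br bond. Slower processes could then take over: oxidation of the benzylic alkoxide to the ketone, reductive loss of bromine, or base-induced silyl migration from the primary to the secondary oxygen followed by closure to a seven-membered ring. A first recourse within the same bond formation is zerovalent palladium catalysis (Pd(OAc)2 with a bulky di-tert-butyl biaryl phosphine, Cs2CO3, toluene).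

The fallback forms the other ring B bond at Cα, O1–C2, with inversion. It sets out from 14 and returns at 16:
- Reduction of 14 with the non-chelating LiBH(s-Bu)3 (THF, −78 °C) should give, by the Felkin–Anh mode, the syn alcohol (1R,2R)-2-[2-bromo-4-(dimethoxymethyl)-6-methoxyphenoxy]-3-[(tert-butyldimethylsilyl)oxy]-1-[3-methoxy-4,5-bis(methoxymethoxy)phenyl]propan-1-ol F1.
- Miyaura borylation (B2pin2, Pd(dppf)Cl2, KOAc, dioxane, 90 °C) converts the bromide into the pinacol boronate F2.
- Oxidation (NaBO3·4H2O, THF/H2O) gives the phenol F3.
- Intramolecular Mitsunobu etherification (PPh3, DIAD, THF) closes ring B with inversion at the carbinol carbon, so 1R,2R becomes 2S,3R, which is 16.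

**Step 9.** The aryloxy oxygen is hindered and a weak donor, so chelation may be incomplete and facial selectivity poor; traces of base could also epimerise C2 of the ketone. The fallback sets the carbinol centre in the C–C bond-forming event instead. It sets out from 6 and returns at 15, bypassing 7 and 14:
- i-Bu2AlH (toluene, −78 °C) reduces 6 to the aldehyde (R)-2-[2-bromo-4-(dimethoxymethyl)-6-methoxyphenoxy]-3-[(tert-butyldimethylsilyl)oxy]propanal F4, used at once.
- Addition of 12 in THF at −78 °C, where the aryloxy oxygen is not expected to chelate magnesium, should follow the Felkin–Anh polar model. For an aldehyde with an incoming aryl group this leads to the anti alcohol 15.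

**Step 4.** Attack of the di-ortho-substituted phenoxide on the alkoxyphosphonium ion may be slow, so alkylation of the hydrazide or elimination could compete. Adventitious acid could also unmask the phenolic acetal. The fallback separates activation from displacement. It sets out from 5 and 2 and returns at 6:
- Tf2O and 2,6-lutidine (CH2Cl2, −78 °C) give the triflate methyl (S)-3-[(tert-butyldimethylsilyl)oxy]-2-[(trifluoromethylsulfonyl)oxy]propanoate F5.
- The potassium phenoxide of 2 (K2CO3, MeCN, 0 °C → rt) displaces the triflate with the same inversion.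

**Step 11.** Acid-induced ionisation of the C2–O1 bond (a benzylic carbon para to an oxygenated ring) and re-closure would erode the cis configuration. Acid mild enough to avoid this may cleave the aryl MOM ethers only slowly. The fallback carries the ring C phenols as benzyl ethers, removed by hydrogenolysis before any acid is used. It sets out from 10 and returns at 17:
- BnBr and K2CO3 (DMF) give 1,2-bis(benzyloxy)-5-bromo-3-methoxybenzene F6.
- Magnesium gives the Grignard reagent F7, which adds to 7 through the tetrahedral adduct F8 to give the ketone F9.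
- Zn(BH4)2 gives the anti alcohol F10, and the CuI-catalysed closure of step 10 gives the bis(benzyl) ether of the dioxane F11.
- H2 over Pd/C in EtOAc with a trace of Et3N gives the catechol F12. Ring A no longer carries bromine and the aldehyde is still an acetal, so neither is at risk.
- Brief treatment with dilute acid (0.5 M aq. HCl, THF, 0 °C), enough for the acetal and the primary silyl ether, then gives 17.

## Further compounds

F1 | step 10 | (1R,2R)-2-[2-bromo-4-(dimethoxymethyl)-6-methoxyphenoxy]-3-[(tert-butyldimethylsilyl)oxy]-1-[3-methoxy-4,5-bis(methoxymethoxy)phenyl]propan-1-ol | COc1cc([C@@H](O)[C@H](Oc2c(Br)cc(C(OC)OC)cc2OC)CO[Si](C)(C)C(C)(C)C)cc(OCOC)c1OCOC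
F2 | step 10 | (1R,2R)-3-[(tert-butyldimethylsilyl)oxy]-2-[4-(dimethoxymethyl)-2-methoxy-6-(4,4,5,5-tetramethyl-1,3,2-dioxaborolan-2-yl)phenoxy]-1-[3-methoxy-4,5-bis(methoxymethoxy)phenyl]propan-1-ol | COc1cc([C@@H](O)[C@H](Oc2c(B3OC(C)(C)C(C)(C)O3)cc(C(OC)OC)cc2OC)CO[Si](C)(C)C(C)(C)C)cc(OCOC)c1OCOC
F3 | step 10 | (1R,2R)-3-[(tert-butyldimethylsilyl)oxy]-2-[4-(dimethoxymethyl)-2-hydroxy-6-methoxyphenoxy]-1-[3-methoxy-4,5-bis(methoxymethoxy)phenyl]propan-1-ol | COc1cc([C@@H](O)[C@H](Oc2c(O)cc(C(OC)OC)cc2OC)CO[Si](C)(C)C(C)(C)C)cc(OCOC)c1OCOC
F4 | step 9 | (R)-2-[2-bromo-4-(dimethoxymethyl)-6-methoxyphenoxy]-3-[(tert-butyldimethylsilyl)oxy]propanal | O=C[C@H](Oc1c(Br)cc(C(OC)OC)cc1OC)CO[Si](C)(C)C(C)(C)C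
F5 | step 4 | methyl (S)-3-[(tert-butyldimethylsilyl)oxy]-2-[(trifluoromethylsulfonyl)oxy]propanoate | COC(=O)[C@@H](OS(=O)(=O)C(F)(F)F)CO[Si](C)(C)C(C)(C)C
F6 | step 11 | 1,2-bis(benzyloxy)-5-bromo-3-methoxybenzene | COc1cc(Br)cc(OCc2ccccc2)c1OCc1ccccc1
F7 | step 11 | [3,4-bis(benzyloxy)-5-methoxyphenyl]magnesium bromide | COc1cc([Mg]Br)cc(OCc2ccccc2)c1OCc1ccccc1
F8 | step 11 | bromomagnesium alkoxide of the N-methoxy-N-methyl hemiaminal formed from F7 and 7 (C2 R; hemiaminal carbon undefined) | COc1cc(C(O[Mg]Br)(N(C)OC)[C@H](Oc2c(Br)cc(C(OC)OC)cc2OC)CO[Si](C)(C)C(C)(C)C)cc(OCc2ccccc2)c1OCc1ccccc1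
F9 | step 11 | (R)-1-[3,4-bis(benzyloxy)-5-methoxyphenyl]-2-[2-bromo-4-(dimethoxymethyl)-6-methoxyphenoxy]-3-[(tert-butyldimethylsilyl)oxy]propan-1-one | COc1cc(C(=O)[C@H](Oc2c(Br)cc(C(OC)OC)cc2OC)CO[Si](C)(C)C(C)(C)C)cc(OCc2ccccc2)c1OCc1ccccc1
F10 | step 11 | (1S,2R)-1-[3,4-bis(benzyloxy)-5-methoxyphenyl]-2-[2-bromo-4-(dimethoxymethyl)-6-methoxyphenoxy]-3-[(tert-butyldimethylsilyl)oxy]propan-1-ol | COc1cc([C@H](O)[C@H](Oc2c(Br)cc(C(OC)OC)cc2OC)CO[Si](C)(C)C(C)(C)C)cc(OCc2ccccc2)c1OCc1ccccc1
F11 | step 11 | (2S,3R)-2-[3,4-bis(benzyloxy)-5-methoxyphenyl]-3-{[(tert-butyldimethylsilyl)oxy]methyl}-7-(dimethoxymethyl)-5-methoxy-2,3-dihydro-1,4-benzodioxine | COc1cc([C@@H]2Oc3cc(C(OC)OC)cc(OC)c3O[C@@H]2CO[Si](C)(C)C(C)(C)C)cc(OCc2ccccc2)c1OCc1ccccc1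
F12 | step 11 | 5-[(2S,3R)-3-{[(tert-butyldimethylsilyl)oxy]methyl}-7-(dimethoxymethyl)-5-methoxy-2,3-dihydro-1,4-benzodioxin-2-yl]-3-methoxybenzene-1,2-diol | COc1cc([C@@H]2Oc3cc(C(OC)OC)cc(OC)c3O[C@@H]2CO[Si](C)(C)C(C)(C)C)cc(O)c1O
A1 | alternative 1 | cis-3-{2-[(tert-butyldimethylsilyl)oxy]-4-{[(tert-butyldimethylsilyl)oxy]methyl}-6-methoxyphenoxy}-2-[3-methoxy-4,5-bis(pivaloyloxy)phenyl]oxetane (enantiomer as drawn) | COc1cc([C@@H]2[C@H](Oc3c(OC)cc(CO[Si](C)(C)C(C)(C)C)cc3O[Si](C)(C)C(C)(C)C)CO2)cc(OC(=O)C(C)(C)C)c1OC(=O)C(C)(C)C
A2 | alternative 1 | 3-methoxy-4,5-bis(pivaloyloxy)benzaldehyde | COc1cc(C=O)cc(OC(=O)C(C)(C)C)c1OC(=O)C(C)(C)C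
A3 | alternative 1 | tert-butyl{[3-[(tert-butyldimethylsilyl)oxy]-4-(ethenyloxy)-5-methoxyphenyl]methoxy}dimethylsilane | C=COc1c(OC)cc(CO[Si](C)(C)C(C)(C)C)cc1O[Si](C)(C)C(C)(C)C
A4 | alternative 2 | methyl (E)-3-{(2S,3R)-3-(hydroxymethyl)-5-methoxy-2-[3-methoxy-4,5-bis(methoxymethoxy)phenyl]-2,3-dihydro-1,4-benzodioxin-7-yl}prop-2-enoate | COc1cc([C@@H]2Oc3cc(/C=C/C(=O)OC)cc(OC)c3O[C@@H]2CO)cc(OCOC)c1OCOC
A5 | alternative 2 | methyl (E)-3-(4-hydroxy-3-methoxy-5-{(S)-[3-methoxy-4,5-bis(methoxymethoxy)phenyl][(2S)-oxiran-2-yl]methoxy}phenyl)prop-2-enoate | COc1cc([C@H](Oc2cc(/C=C/C(=O)OC)cc(OC)c2O)[C@@H]2CO2)cc(OCOC)c1OCOC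
A6 | alternative 3 | (2S,3R)-5-methoxy-3-[(methoxymethoxy)methyl]-2-[3-methoxy-4,5-bis(methoxymethoxy)phenyl]-2,3-dihydro-1,4-benzodioxine-7-carbaldehyde | COc1cc([C@@H]2Oc3cc(C=O)cc(OC)c3O[C@@H]2COCOC)cc(OCOC)c1OCOC
A7 | alternative 3 | 4-bromo-3-hydroxy-5-methoxybenzaldehyde | COc1cc(C=O)cc(O)c1Br
A8 | alternative 3 | (2R,3R)-2-[(methoxymethoxy)methyl]-3-[3-methoxy-4,5-bis(methoxymethoxy)phenyl]oxirane | COc1cc([C@H]2O[C@@H]2COCOC)cc(OCOC)c1OCOC
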